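**Set-up.** Red holds 1.1 mM of Z against 20 mM of G, so at one Z per X, which is this reckoning's assumption, its X stops at 5.50% of the G charged.

| setting | red | ochre | summer | autumn | midnight | dusk |
|---|---|---|---|---|---|---|
| G | 20 mM | 20 mM | 20 mM | 20 mM | 20 mM | 20 mM |
| Z | 1.1 mM | 48 mM | 2.00 mM | 6.00 mM | 20.0 mM | 60.0 mM |
| D | 2 µM | 2 µM | 2.0 µM | 2.0 µM | 2.0 µM | 2.0 µM |
| remark | run made earlier | run made earlier |  |  |  |  |
| time |  |  | 2.5 d | 2.5 d | 2.5 d | 2.5 d |

- red (time / h: X / %, G / %): 1.50: 0, 99.7; 5.00: 0.7, 99.6; 8.00: 0.8, 98.6; 12.0: 1.0, 98.5; 20.0: 2.4, 97.6; 25.0: 2.8, 97.3; 30.0: 3.1, 96.3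
- ochre (time / h: X / %, G / %): 4.00: 13.0, 86.5; 8.00: 25.0, 74.1; 12.0: 34.6, 62.9; 15.0: 40.9, 55.0; 20.0: 48.7, 42.9; 25.0: 54.0, 33.8; 30.0: 56.4, 25.2

(standard deviation of a reading: 0.3 percentage points)

- the numbers in the tables scatter with a standard deviation of 0.3 percentage points
- "hardly changes" means that all values lie within two and a half points (for a concentration: within two and a half percent of the largest)

- amount of X at the end, in percent of the G charged for summer, autumn, midnight, dusk, in this order
- the shape of the row from first to last (rises all the way / rises, then falls / falls, then rises / falls all the way / hardly changes)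

**The puzzle.** Red's X climbs almost straight to 3.1%. Yet at one Z per X, that amount has used 56.4% of the Z charged. A straight line and a reagent more than half spent do not seem to go together.

**Clearing it.** G barely moves in red, standing at 96.3% after 30.0 h. Enzyme and G then act as a constant, and Z decays as a pseudo-first-order species. Let τ be the half-life of Z, the time over which Z halves at a small charge: red's last reading gives 25.1 h. The gap between X and its ceiling also halves every τ. At mid-run, this curve stands 0.32 percentage points above the straight chord, and the scatter is 0.3 points. The bend therefore hides in the readings.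

**Own reckoning.** Ochre's first reading, read the same way, gives 49.8 h, longer than red's τ. So τ, as read, stretches with the charge of Z, and it is carried here to the small charges of summer and autumn. Summer should end near 8.10% of X and autumn near 24.3%.

**Forecast and result.** The forecast, which holds that “Z acts as an activator and is not consumed”, gives more than this reckoning for summer and autumn, with a row of 12%, 30%, 54%, 40% and the shape "rises, then falls". The flasks give 7.55%, 21.1%, 51.6%, 35.2%, and the shape is "rises, then falls".

    Z + GD ⇌ ZGD (K = 28.0 M⁻¹, k = 2.20 × 10⁵ M⁻¹ h⁻¹)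
    ZGD → D + X (k = 850 h⁻¹)
    Z + D + X → D + Q (k = 4.90 × 10⁵ M⁻² h⁻¹)
    G + D ⇌ GD (K = 72.0 M⁻¹, k = 1.30 × 10⁶ M⁻¹ h⁻¹)

**Z running down.** With τ, summer should keep 19.0% of its Z at the end. The summer flask keeps 23%, and autumn, charged with 6.00 mM of Z, keeps 24% of its own charge. This loss of Z costs summer part of its X: with Z held at its charge, summer ends at 13.9% of X instead of 7.55%.

(The runs come from a simulation from invented constants; the scatter is artificial.)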